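Compound numbers refer to the steps and the compound list below; the target is 21.

## The problem

The target (21) is an unsymmetrical biflavonoid. C6 of a 3,7-dihydroxy-4'-methoxyflavone (the flavonol half) is bonded to C3' of a 5-hydroxy-7,4'-dimethoxyflavone (the flavone half), so three benzene rings and two 4-pyranones surround one biaryl bond. That bond is the hard part: it joins two electron-rich carbons, each ortho to an oxygen (the C7 hydroxyl on one side, the C4' methoxyl on the other), and the flavonol ring A that carries it is a 1,2,4,5-tetrasubstituted benzene for which no simple building block exists. The molecule has no stereocentre, so the selectivity questions are regiochemistry and the differentiation of six oxygen functions. Three methyl ethers must stay and three hydroxyls (flavonol C3 and C7, flavone C5) must end free. The 4-pyranone rings are opened at C2 by hot aqueous alkali, the enolic C3 hydroxyl is readily acylated and oxidized, the C2=C3 bonds limit reductions, and the methyl ethers rule out strong Lewis acids for deprotection. The enabling feature is the pattern of flavonol ring A: oxygen on C7 and C8a in a 1,3 relation, the acyl carbon C4 on C4a, the anisole ring on C6, and hydrogen on C5 and C8. This is a 5-aryl-2,4-dihydroxyacetophenone, and it divides into a four-carbon 1,3-dioxygenated diene (C6, C7, C8, C8a, aryl on C6) and a two-carbon acetylenic ketone (C5, C4a). Ring A can therefore be made by cycloaddition, with the biaryl bond already present as the aryl–CH2 bond of an arylacetic acid.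

## Retrosynthesis

**21 ⇒ 20 (two O–benzyl bonds).** The flavone C5 hydroxyl is hydrogen-bonded to its carbonyl and can be carried free. The flavonol C3 and C7 hydroxyls must be masked through alkaline, acid chloride and enolate steps. Benzyl ethers on both are chosen because one neutral hydrogenolysis removes them from 20 and leaves the three methyl ethers alone.

**20 ⇒ 19 ⇒ 16 + 17 (flavone ring C: O1–C2 and C3–C4).** The Baker–Venkataraman-type cut is preferred over a chalcone route or a cross-coupling at flavone C2. Its partner, 1-(2,6-dihydroxy-4-methoxyphenyl)ethanone 17, is commercial and already holds flavone ring A with the correct oxygens. Diketone 19 should arise by C-aroylation of the lithium polyanion of unprotected 17 with acid chloride 18 (from acid 16), then close with acid. The forward step must acylate at carbon, not oxygen, and must tolerate the benzyloxychromone of 18.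

**16 ⇒ 15 (aryl–CO2H bond).** The carboxyl carbon is introduced late by palladium-catalysed hydroxycarbonylation of aryl bromide 15. A bromide is preferred to an ester carried from the start because it is inert to amide base, silylation, the cycloaddition, alkali and alkaline peroxide, and it is present in the commercial acid 1. The forward step must work on an electron-rich bromide without harming the chromone.

**15 ⇒ 14 ⇒ 12 ⇒ 10 + 11 (flavonol ring C).** Benzyl ether 15 comes from flavonol 14. The O1–C2 bond and the C3 oxygen of 14 are traced to an Algar–Flynn–Oyamada oxidation of 2'-hydroxychalcone 12, which installs the C3 hydroxyl in the ring-closing event. Chalcone 12 is cut at its Cα=Cβ bond into acetophenone 10 and 4-methoxybenzaldehyde 11 (Claisen–Schmidt). The precursor is one aromatic ring smaller and the reagents are commodity chemicals.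

**10 ⇒ 9 ⇒ 6 + 7 (flavonol ring A: C5–C6 and C4a–C8a).** Benzyl ether 10 comes from resorcinol 9 by alkylation of the hydroxyl that is not hydrogen-bonded to the ketone. Ring A of 9 is then cut into diene 6 and but-3-yn-2-one 7, through cycloadduct 8. The neighbouring options are a cross-coupling to a halogenated resacetophenone or acetylation of a 4-arylresorcinol. Both would have to form the doubly ortho-oxygenated biaryl bond between two electron-rich partners, and the coupling would also have to spare the bromide needed later. The cycloaddition avoids this, since the biaryl bond is never formed as such. The forward reaction needs one regiochemistry, [4+2] ring closure in place of closure through the central diene carbon, and aromatization by loss of methanol and the silyl groups.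

**6 ⇒ 5 ⇒ 4 ⇒ 1 + 2 (diene).** Diene 6 is the bis-silyl dienol ether of β-ketoester 4, made in two O-silylations via enoate 5. Ketoester 4 comes from 2-(5-bromo-2-methoxyphenyl)acetic acid 1 by two-carbon homologation with Meldrum's acid 2, through adduct 3. The CH2 and carboxyl carbons of 1 become C6 and C7, and the two carbons from 2 become C8 and C8a.

## Roads not taken

Alternative 1: The cut is the C2=C3 bond of the flavone ring C. Acylphosphorane A1, whose ortho phenol oxygen carries the biaryl aroyl group as an ester, would cyclize on heating by attack of the ylide carbon on the ester carbonyl, giving the tri-O-benzyl derivative A2 of the target. Its merit is a neutral ring closure with no enolate O/C ambiguity and no acid; in that respect it is gentler than the acid cyclodehydration of 19 and arguably better. Its weakness is that it only closes the easiest ring. The biaryl acid 16 is still required, so the real problem (flavonol ring A with its biaryl bond) is untouched. In addition, the phosphorane needs a desymmetrized, monobenzylated derivative of 17, a third benzyl group, a stabilized ylide reacting with a poor acceptor at high temperature, and removal of stoichiometric phosphorus waste from a polar product. The chosen plan reaches the same ring from unprotected 17 in two steps, and its key step addresses the hard ring.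

Alternative 2: The cut is C3–C4 and O1–C2 of the flavonol pyranone. Salicylaldehyde A3 and sulfoxonium ylide A4 would be annulated by a cationic pentamethylcyclopentadienyl catalyst of trivalent rhodium through aldehyde C–H activation, carbene insertion and cyclodehydration, giving flavone ester A5. It is convergent and catalytic, and it carries the carboxyl carbon as an ester from the start, so it needs no carbonylation; on these points it is better than the chosen plan. Against this, A5 has hydrogen at C3, so the flavonol hydroxyl must be added later by a separate oxidation. More seriously, the biaryl bond of A3 still has to be made by coupling two ortho-oxygenated arenes, which is the difficulty the chosen plan removes. The chosen plan also obtains the C3 hydroxyl in the ring closure from hydrogen peroxide, inherits the biaryl regiochemistry from 1, and uses no precious metal before step 9.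

Alternative 3: The cut is four bonds of the flavone ring A. Wolff rearrangement of diazoketone A6 would give a pyranyl ketene that adds methoxyethyne A7; four-electron ring opening of the cyclobutenone and six-electron closure would then give flavone A8. The 5-hydroxy-7-methoxy pattern would appear in one operation with the C5 hydroxyl already free, which forms more bonds per step than the chosen cycloaddition. Its weakness is that it spends this power on the one ring that can be bought complete (17). A6 needs the biaryl in place, a 4-oxopyran-2-carboxylic acid and a diazoalkane step, and A7 is volatile and unstable. The flavonol half would then have to be built from the bromide of A8 (acetyl introduction, selective debenzylation, chalcone formation, alkaline oxidation) in the presence of a finished, base-sensitive flavone. The chosen plan uses its ring construction on flavonol ring A, which has no commercial equivalent, and keeps the fragile flavone for the last steps.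

Key step: step 4

Assumption: the biaryl axis, flanked by one hydroxyl and one methoxyl group, is taken to rotate freely at room temperature, so 21 and all aromatic intermediates are treated as achiral.

## Route

Step 1
Reactants: 1 2-(5-bromo-2-methoxyphenyl)acetic acid; 2 2,2-dimethyl-1,3-dioxane-4,6-dione (Meldrum's acid)
Product: 4 methyl 4-(5-bromo-2-methoxyphenyl)-3-oxobutanoate, via acyl Meldrum's acid 3 (not isolated)
Conditions: DCC, DMAP, CH2Cl2, 0 °C to rt; filter, concentrate; then MeOH, reflux
Reagents that add atoms: methanol, CO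
Why: Carbodiimide C-acylation of Meldrum's acid by the arylacetic acid, then methanolysis of adduct 3 with loss of acetone and carbon dioxide, is the standard two-carbon homologation of an acid to a β-ketoester; the bromide and the methyl ether are inert.

Step 2
Reactants: 4 methyl 4-(5-bromo-2-methoxyphenyl)-3-oxobutanoate
Product: 5 methyl (2E)-4-(5-bromo-2-methoxyphenyl)-3-(trimethylsilyloxy)but-2-enoate
Conditions: Me3SiCl, Et3N, toluene, rt; filtration under N2
Reagents that add atoms: chlorotrimethylsilane, C[Si](C)(C)Cl
Why: Soft enolization of the doubly activated C2–H and O-silylation of the ketone oxygen (silyl enol ether formation); the enoate geometry, drawn E, is immaterial because this bond becomes the central single bond of the diene.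

Step 3
Reactants: 5 methyl (2E)-4-(5-bromo-2-methoxyphenyl)-3-(trimethylsilyloxy)but-2-enoate
Product: 6 (1Z,3Z)-4-(5-bromo-2-methoxyphenyl)-1-methoxy-1,3-bis(trimethylsilyloxy)buta-1,3-diene
Conditions: LiN(i-Pr)2, THF, −78 °C; Me3SiCl, −78 °C to rt; nonaqueous work-up, used crude
Reagents that add atoms: chlorotrimethylsilane, C[Si](C)(C)Cl
Why: Kinetic γ-deprotonation at the benzylic, vinylogous CH2 and O-silylation of the ester dienolate (silyl ketene acetal formation); the amide base does not exchange with the aryl bromide at −78 °C, and 4-substituted dienes of this class are expected with the C4 substituent cis to the silyloxy group, which places the aryl group outward.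

Step 4
Reactants: 6 (1Z,3Z)-4-(5-bromo-2-methoxyphenyl)-1-methoxy-1,3-bis(trimethylsilyloxy)buta-1,3-diene; 7 but-3-yn-2-one
Product: 9 1-[5-(5-bromo-2-methoxyphenyl)-2,4-dihydroxyphenyl]ethanone, via cycloadduct 8 (not isolated)
Conditions: 7 (2 equiv), toluene, −20 °C to rt, then 50 °C (sealed vessel), no Lewis acid; then 1 M HCl, THF, rt
Reagents that add atoms: none
Why: Normal-electron-demand Diels–Alder reaction: the aryl-bearing terminus C4 has the largest HOMO coefficient (γ-carbon of an ester dienolate, reinforced by the C3 silyloxy group) and bonds to the ynone β-carbon while the ketene acetal carbon C1 bonds to the α-carbon, closing the six-membered carbocycle in a concerted but asynchronous [4+2] mode (at the polar extreme, Mukaiyama–Michael addition followed by collapse of the allenolate onto the silyloxy-stabilized cation at C1 gives the same two bonds). Cycloadduct 8 has a mixed methyl silyl ketal at C1 and a doubly allylic hydrogen at C4, so loss of methanol and acid cleavage of the two silyl ethers aromatize it to the resorcinol, with the acetyl group ortho to the C1-derived hydroxyl and the aryl group ortho to the C3-derived hydroxyl. The closest known reaction type is the cycloaddition of 1-alkoxy-1,3-bis(silyloxy)buta-1,3-dienes and related 1,3-dioxygenated dienes with acetylenic ketones and esters, which gives acylresorcinols and resorcylates after the same elimination. The two stereocentres of 8 (cis from suprafacial addition to the diene as drawn) need no control because both are erased on aromatization, and 9 has none. Regiochemistry is secured by the matched polarization of the diene (donors at C1 and C3) and the ynone; [4+2] closure over [3+3] Michael–aldol closure of C2 onto the ketone is favoured by omitting any Lewis acid, so the silyl groups stay on oxygen until both bonds exist; addition to C≡C over C=O is the thermal preference of ynones. The outward aryl group leaves the s-cis conformation accessible and the aryl bromide is a spectator.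

Step 5
Reactants: 9 1-[5-(5-bromo-2-methoxyphenyl)-2,4-dihydroxyphenyl]ethanone
Product: 10 1-[4-(benzyloxy)-5-(5-bromo-2-methoxyphenyl)-2-hydroxyphenyl]ethanone
Conditions: BnBr (1.05 equiv), K2CO3, acetone, reflux
Reagents that add atoms: benzyl bromide, BrCc1ccccc1
Why: Williamson etherification; the C4 hydroxyl para to the acetyl group is the more acidic and more nucleophilic one, while the C2 hydroxyl is held in a hydrogen bond to the ketone, as in the selective 4-O-alkylation of 2,4-dihydroxyacetophenone.

Step 6
Reactants: 10 1-[4-(benzyloxy)-5-(5-bromo-2-methoxyphenyl)-2-hydroxyphenyl]ethanone; 11 4-methoxybenzaldehyde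
Product: 12 (2E)-1-[4-(benzyloxy)-5-(5-bromo-2-methoxyphenyl)-2-hydroxyphenyl]-3-(4-methoxyphenyl)prop-2-en-1-one
Conditions: KOH (50% aq), EtOH, rt
Reagents that add atoms: none
Why: Claisen–Schmidt condensation of a methyl ketone with a non-enolizable aldehyde gives the (E)-2'-hydroxychalcone under thermodynamic control; benzyl ether, methyl ethers and bromide are stable to alkali.

Step 7
Reactants: 12 (2E)-1-[4-(benzyloxy)-5-(5-bromo-2-methoxyphenyl)-2-hydroxyphenyl]-3-(4-methoxyphenyl)prop-2-en-1-one
Product: 14 7-(benzyloxy)-6-(5-bromo-2-methoxyphenyl)-3-hydroxy-2-(4-methoxyphenyl)-4H-chromen-4-one, via trans-dihydroflavonol 13 (not isolated)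
Conditions: 30% aq H2O2, 2 M aq NaOH, MeOH/THF, 0 °C to rt; then 1 M HCl
Reagents that add atoms: hydrogen peroxide, OO
Why: Algar–Flynn–Oyamada oxidation: alkaline peroxide converts the 2'-hydroxychalcone through trans-dihydroflavonol 13 into the flavonol, and the absence of a 6' substituent disfavours the aurone pathway; the transient C2 and C3 stereocentres of 13 are lost on oxidation.

Step 8
Reactants: 14 7-(benzyloxy)-6-(5-bromo-2-methoxyphenyl)-3-hydroxy-2-(4-methoxyphenyl)-4H-chromen-4-one
Product: 15 3,7-bis(benzyloxy)-6-(5-bromo-2-methoxyphenyl)-2-(4-methoxyphenyl)-4H-chromen-4-one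
Conditions: BnBr, K2CO3, DMF, rt
Reagents that add atoms: benzyl bromide, BrCc1ccccc1
Why: Williamson etherification of the acidic enolic C3 hydroxyl; it masks the only remaining hydroxyl before acid chloride and enolate chemistry and matches the C7 benzyl ether for a single final deprotection.

Step 9
Reactants: 15 3,7-bis(benzyloxy)-6-(5-bromo-2-methoxyphenyl)-2-(4-methoxyphenyl)-4H-chromen-4-one
Product: 16 3-[3,7-bis(benzyloxy)-2-(4-methoxyphenyl)-4-oxo-4H-chromen-6-yl]-4-methoxybenzoic acid
Conditions: Pd(OAc)2 (5 mol %), Xantphos (6 mol %), CO (1 atm), Et3N, H2O, 1,4-dioxane, 90 °C; then 1 M HCl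
Reagents that add atoms: carbon monoxide, [C-]#[O+]; water, O
Why: Palladium-catalysed hydroxycarbonylation (Heck carbonylation): oxidative addition of the aryl bromide to zerovalent palladium, CO insertion and hydrolysis of the acylpalladium intermediate; the wide-bite-angle ligand permits atmospheric CO, and the bromide is unhindered (meta to the biaryl bond).

Step 10
Reactants: 16 3-[3,7-bis(benzyloxy)-2-(4-methoxyphenyl)-4-oxo-4H-chromen-6-yl]-4-methoxybenzoic acid; 17 1-(2,6-dihydroxy-4-methoxyphenyl)ethanone
Product: 19 1-{3-[3,7-bis(benzyloxy)-2-(4-methoxyphenyl)-4-oxo-4H-chromen-6-yl]-4-methoxyphenyl}-3-(2,6-dihydroxy-4-methoxyphenyl)propane-1,3-dione, via acid chloride 18 (not isolated)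
Conditions: 16, (COCl)2, DMF (cat.), CH2Cl2, 0 °C to rt, evaporate; 17, LiN(SiMe3)2 (4.2 equiv), THF, −78 to −10 °C, then 18 in THF, −78 °C to rt; 1 M HCl
Reagents that add atoms: none
Why: Acid chloride formation followed by Claisen-type C-aroylation of the lithium polyanion of the hydroxyacetophenone, the direct variant of the Baker–Venkataraman synthesis; the phenols are masked as lithium phenoxides, so 17 needs no protecting group, and the terminal enolate carbon is the most nucleophilic site.

Step 11
Reactants: 19 1-{3-[3,7-bis(benzyloxy)-2-(4-methoxyphenyl)-4-oxo-4H-chromen-6-yl]-4-methoxyphenyl}-3-(2,6-dihydroxy-4-methoxyphenyl)propane-1,3-dione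
Product: 20 3,7-bis(benzyloxy)-6-[5-(5-hydroxy-7-methoxy-4-oxo-4H-chromen-2-yl)-2-methoxyphenyl]-2-(4-methoxyphenyl)-4H-chromen-4-one
Conditions: AcOH, H2SO4 (cat.), 80 °C
Reagents that add atoms: none
Why: Acid-catalysed cyclodehydration of an o-hydroxyaryl 1,3-diketone (last stage of the Baker–Venkataraman flavone synthesis); either of the two equivalent phenols closes ring C and the other becomes the hydrogen-bonded C5 hydroxyl, and any partial benzyl loss is harmless because step 12 removes both.

Step 12
Reactants: 20 3,7-bis(benzyloxy)-6-[5-(5-hydroxy-7-methoxy-4-oxo-4H-chromen-2-yl)-2-methoxyphenyl]-2-(4-methoxyphenyl)-4H-chromen-4-one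
Product: 21 3,7-dihydroxy-6-[5-(5-hydroxy-7-methoxy-4-oxo-4H-chromen-2-yl)-2-methoxyphenyl]-2-(4-methoxyphenyl)-4H-chromen-4-one
Conditions: H2 (1 atm), 10% Pd/C, THF/MeOH, rt
Reagents that add atoms: none
Why: Hydrogenolysis of the two benzyl ethers over palladium on carbon; methyl ethers are untouched and the conjugated pyranone C2=C3 bonds are not reduced at atmospheric pressure and room temperature.

## Compound list

1 | 2-(5-bromo-2-methoxyphenyl)acetic acid | COc1ccc(Br)cc1CC(=O)O | starting material
2 | 2,2-dimethyl-1,3-dioxane-4,6-dione (Meldrum's acid) | CC1(C)OC(=O)CC(=O)O1 | starting material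
3 | 5-[2-(5-bromo-2-methoxyphenyl)-1-hydroxyethylidene]-2,2-dimethyl-1,3-dioxane-4,6-dione | CC1(C)OC(=O)C(=C(O)Cc2cc(Br)ccc2OC)C(=O)O1 | intermediate
4 | methyl 4-(5-bromo-2-methoxyphenyl)-3-oxobutanoate | COC(=O)CC(=O)Cc1cc(Br)ccc1OC | intermediate
5 | methyl (2E)-4-(5-bromo-2-methoxyphenyl)-3-(trimethylsilyloxy)but-2-enoate | COC(=O)/C=C(\Cc1cc(Br)ccc1OC)O[Si](C)(C)C | intermediate
6 | (1Z,3Z)-4-(5-bromo-2-methoxyphenyl)-1-methoxy-1,3-bis(trimethylsilyloxy)buta-1,3-diene | CO/C(O[Si](C)(C)C)=C/C(O[Si](C)(C)C)=C/c1cc(Br)ccc1OC | intermediate
7 | but-3-yn-2-one | CC(=O)C#C | starting material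
8 | 1-[6-(5-bromo-2-methoxyphenyl)-3-methoxy-3,5-bis(trimethylsilyloxy)cyclohexa-1,4-dien-1-yl]ethanone (racemic, aryl and methoxy cis; one enantiomer drawn) | CC(=O)C1=C[C@H](c2cc(Br)ccc2OC)C(O[Si](C)(C)C)=C[C@@]1(OC)O[Si](C)(C)C | intermediate
9 | 1-[5-(5-bromo-2-methoxyphenyl)-2,4-dihydroxyphenyl]ethanone | CC(=O)c1cc(-c2cc(Br)ccc2OC)c(O)cc1O | intermediate
10 | 1-[4-(benzyloxy)-5-(5-bromo-2-methoxyphenyl)-2-hydroxyphenyl]ethanone | CC(=O)c1cc(-c2cc(Br)ccc2OC)c(OCc2ccccc2)cc1O | intermediate
11 | 4-methoxybenzaldehyde | COc1ccc(C=O)cc1 | starting material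
12 | (2E)-1-[4-(benzyloxy)-5-(5-bromo-2-methoxyphenyl)-2-hydroxyphenyl]-3-(4-methoxyphenyl)prop-2-en-1-one | COc1ccc(/C=C/C(=O)c2cc(-c3cc(Br)ccc3OC)c(OCc3ccccc3)cc2O)cc1 | intermediate
13 | trans-7-(benzyloxy)-6-(5-bromo-2-methoxyphenyl)-3-hydroxy-2-(4-methoxyphenyl)chroman-4-one (racemic; one enantiomer drawn) | O=C1c2cc(-c3cc(Br)ccc3OC)c(OCc3ccccc3)cc2O[C@@H](c2ccc(OC)cc2)[C@@H]1O | intermediate
14 | 7-(benzyloxy)-6-(5-bromo-2-methoxyphenyl)-3-hydroxy-2-(4-methoxyphenyl)-4H-chromen-4-one | COc1ccc(-c2oc3cc(OCc4ccccc4)c(-c4cc(Br)ccc4OC)cc3c(=O)c2O)cc1 | intermediate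
15 | 3,7-bis(benzyloxy)-6-(5-bromo-2-methoxyphenyl)-2-(4-methoxyphenyl)-4H-chromen-4-one | COc1ccc(-c2oc3cc(OCc4ccccc4)c(-c4cc(Br)ccc4OC)cc3c(=O)c2OCc2ccccc2)cc1 | intermediate
16 | 3-[3,7-bis(benzyloxy)-2-(4-methoxyphenyl)-4-oxo-4H-chromen-6-yl]-4-methoxybenzoic acid | COc1ccc(-c2oc3cc(OCc4ccccc4)c(-c4cc(C(=O)O)ccc4OC)cc3c(=O)c2OCc2ccccc2)cc1 | intermediate
17 | 1-(2,6-dihydroxy-4-methoxyphenyl)ethanone | CC(=O)c1c(O)cc(OC)cc1O | starting material
18 | 3-[3,7-bis(benzyloxy)-2-(4-methoxyphenyl)-4-oxo-4H-chromen-6-yl]-4-methoxybenzoyl chloride | COc1ccc(-c2oc3cc(OCc4ccccc4)c(-c4cc(C(=O)Cl)ccc4OC)cc3c(=O)c2OCc2ccccc2)cc1 | intermediate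
19 | 1-{3-[3,7-bis(benzyloxy)-2-(4-methoxyphenyl)-4-oxo-4H-chromen-6-yl]-4-methoxyphenyl}-3-(2,6-dihydroxy-4-methoxyphenyl)propane-1,3-dione | COc1ccc(-c2oc3cc(OCc4ccccc4)c(-c4cc(C(=O)CC(=O)c5c(O)cc(OC)cc5O)ccc4OC)cc3c(=O)c2OCc2ccccc2)cc1 | intermediate
20 | 3,7-bis(benzyloxy)-6-[5-(5-hydroxy-7-methoxy-4-oxo-4H-chromen-2-yl)-2-methoxyphenyl]-2-(4-methoxyphenyl)-4H-chromen-4-one | COc1ccc(-c2oc3cc(OCc4ccccc4)c(-c4cc(-c5cc(=O)c6c(O)cc(OC)cc6o5)ccc4OC)cc3c(=O)c2OCc2ccccc2)cc1 | intermediate
21 | 3,7-dihydroxy-6-[5-(5-hydroxy-7-methoxy-4-oxo-4H-chromen-2-yl)-2-methoxyphenyl]-2-(4-methoxyphenyl)-4H-chromen-4-one | COc1ccc(-c2oc3cc(O)c(-c4cc(-c5cc(=O)c6c(O)cc(OC)cc6o5)ccc4OC)cc3c(=O)c2O)cc1 | target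

## Step count and risk

Total: 12 steps. Longest linear sequence: 12 steps (1 to 21); 2, 7, 11 and 17 enter as commercial reagents.

**Step 4 (key step).** The likeliest failure is diversion of the ring closure. After the first bond forms between the aryl-bearing terminus and the ynone β-carbon, the central diene carbon can close onto the ketone carbonyl ([3+3] Michael–aldol course), or adventitious protodesilylation can stop the sequence at the open-chain Michael adduct. Oligomerization of the ynone and slow reaction of any diene fraction with an inward aryl group would lower conversion further. The fallback sets out from diene 6 and changes the two-carbon partner to methyl propiolate (toluene, 60–80 °C; then 1 M HCl, THF), whose ester carbonyl does not invite aldol closure. The cycloadduct methyl 6-(5-bromo-2-methoxyphenyl)-3-methoxy-3,5-bis(trimethylsilyloxy)cyclohexa-1,4-diene-1-carboxylate F1 is not isolated and should aromatize to methyl 5-(5-bromo-2-methoxyphenyl)-2,4-dihydroxybenzoate F2. Saponification (aq NaOH, MeOH, reflux) would give 5-(5-bromo-2-methoxyphenyl)-2,4-dihydroxybenzoic acid F3. Excess MeLi (THF, 0 °C) would then convert the lithium carboxylate into the methyl ketone, returning to the route at 9.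

**Step 7.** The oxidation may stall at the dihydroflavonol stage, or the electron-rich enone may suffer oxidative cleavage in alkaline peroxide; poor solubility of the phenoxide would aggravate both. The fallback sets out from chalcone 12 and separates ring closure from hydroxylation. I2 (cat.) in DMSO at 120 °C should give 7-(benzyloxy)-6-(5-bromo-2-methoxyphenyl)-2-(4-methoxyphenyl)-4H-chromen-4-one F4. Dimethyldioxirane (acetone/CH2Cl2, 0 °C) would epoxidize its C2=C3 bond to 7-(benzyloxy)-6-(5-bromo-2-methoxyphenyl)-2,3-epoxy-2-(4-methoxyphenyl)chroman-4-one F5. Catalytic p-TsOH would open and tautomerize the epoxide to the flavonol, returning at 14.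

**Step 9.** Attack of hydroxide or water at C2 of the benzyloxychromone under hot basic conditions, and hydrodebromination competing with CO insertion, are the main concerns. The fallback sets out from 15 and separates the palladium step from water. Anhydrous methoxycarbonylation (Pd(OAc)2, Xantphos, CO 1 atm, MeOH, Et3N, 70 °C) would give methyl 3-[3,7-bis(benzyloxy)-2-(4-methoxyphenyl)-4-oxo-4H-chromen-6-yl]-4-methoxybenzoate F6. Saponification with LiOH (THF/H2O, rt) returns to the route at 16.

**Step 10.** The acid chloride may acylate a phenoxide oxygen instead of the enolate carbon, the diketone may be acylated a second time, or the enolate may add to C2 of the chromone in 18. The fallback sets out from 17 and 18 and follows the two-stage Baker–Venkataraman course. O-aroylation (pyridine, CH2Cl2, 0 °C to rt) would give 2-acetyl-3-hydroxy-5-methoxyphenyl 3-[3,7-bis(benzyloxy)-2-(4-methoxyphenyl)-4-oxo-4H-chromen-6-yl]-4-methoxybenzoate F7. Base-induced 1,5-acyl shift (powdered KOH, pyridine, 50 °C) returns to the route at 19.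

## Further compounds

F1 | step 4 | methyl 6-(5-bromo-2-methoxyphenyl)-3-methoxy-3,5-bis(trimethylsilyloxy)cyclohexa-1,4-diene-1-carboxylate (racemic, aryl and methoxy cis) | COC(=O)C1=C[C@H](c2cc(Br)ccc2OC)C(O[Si](C)(C)C)=C[C@@]1(OC)O[Si](C)(C)C
F2 | step 4 | methyl 5-(5-bromo-2-methoxyphenyl)-2,4-dihydroxybenzoate | COC(=O)c1cc(-c2cc(Br)ccc2OC)c(O)cc1O
F3 | step 4 | 5-(5-bromo-2-methoxyphenyl)-2,4-dihydroxybenzoic acid | OC(=O)c1cc(-c2cc(Br)ccc2OC)c(O)cc1O
F4 | step 7 | 7-(benzyloxy)-6-(5-bromo-2-methoxyphenyl)-2-(4-methoxyphenyl)-4H-chromen-4-one | COc1ccc(-c2cc(=O)c3cc(-c4cc(Br)ccc4OC)c(OCc4ccccc4)cc3o2)cc1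
F5 | step 7 | 7-(benzyloxy)-6-(5-bromo-2-methoxyphenyl)-2,3-epoxy-2-(4-methoxyphenyl)chroman-4-one (racemic, cis-fused epoxide) | O=C1c2cc(-c3cc(Br)ccc3OC)c(OCc3ccccc3)cc2O[C@]2(c3ccc(OC)cc3)O[C@H]12
F6 | step 9 | methyl 3-[3,7-bis(benzyloxy)-2-(4-methoxyphenyl)-4-oxo-4H-chromen-6-yl]-4-methoxybenzoate | COc1ccc(-c2oc3cc(OCc4ccccc4)c(-c4cc(C(=O)OC)ccc4OC)cc3c(=O)c2OCc2ccccc2)cc1
F7 | step 10 | 2-acetyl-3-hydroxy-5-methoxyphenyl 3-[3,7-bis(benzyloxy)-2-(4-methoxyphenyl)-4-oxo-4H-chromen-6-yl]-4-methoxybenzoate | COc1ccc(-c2oc3cc(OCc4ccccc4)c(-c4cc(C(=O)Oc5cc(OC)cc(O)c5C(C)=O)ccc4OC)cc3c(=O)c2OCc2ccccc2)cc1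
A1 | alternative 1 | 3-(benzyloxy)-5-methoxy-2-[(triphenyl-λ5-phosphanylidene)acetyl]phenyl 3-[3,7-bis(benzyloxy)-2-(4-methoxyphenyl)-4-oxo-4H-chromen-6-yl]-4-methoxybenzoate | COc1ccc(-c2oc3cc(OCc4ccccc4)c(-c4cc(C(=O)Oc5cc(OC)cc(OCc6ccccc6)c5C(=O)C=P(c5ccccc5)(c5ccccc5)c5ccccc5)ccc4OC)cc3c(=O)c2OCc2ccccc2)cc1
A2 | alternative 1 | 3,7,5-tri-O-benzyl derivative of the target (benzyl on flavonol O3 and O7 and on flavone O5) | COc1ccc(-c2oc3cc(OCc4ccccc4)c(-c4cc(-c5cc(=O)c6c(OCc7ccccc7)cc(OC)cc6o5)ccc4OC)cc3c(=O)c2OCc2ccccc2)cc1
A3 | alternative 2 | methyl 3-[2-(benzyloxy)-5-formyl-4-hydroxyphenyl]-4-methoxybenzoate | COC(=O)c1ccc(OC)c(-c2cc(C=O)c(O)cc2OCc2ccccc2)c1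
A4 | alternative 2 | 2-(dimethyloxo-λ6-sulfanylidene)-1-(4-methoxyphenyl)ethanone | COc1ccc(C(=O)C=S(C)(C)=O)cc1
A5 | alternative 2 | methyl 3-[7-(benzyloxy)-2-(4-methoxyphenyl)-4-oxo-4H-chromen-6-yl]-4-methoxybenzoate | COc1ccc(-c2cc(=O)c3cc(-c4cc(C(=O)OC)ccc4OC)c(OCc4ccccc4)cc3o2)cc1
A6 | alternative 3 | 2-(2-diazoacetyl)-6-{3-[2,4-bis(benzyloxy)-5-bromophenyl]-4-methoxyphenyl}-4H-pyran-4-one | COc1ccc(-c2cc(=O)cc(C(=O)C=[N+]=[N-])o2)cc1-c1cc(Br)c(OCc2ccccc2)cc1OCc1ccccc1
A7 | alternative 3 | methoxyethyne | COC#C
A8 | alternative 3 | 2-{3-[2,4-bis(benzyloxy)-5-bromophenyl]-4-methoxyphenyl}-5-hydroxy-7-methoxy-4H-chromen-4-one | COc1cc(O)c2c(=O)cc(-c3ccc(OC)c(-c4cc(Br)c(OCc5ccccc5)cc4OCc4ccccc4)c3)oc2c1
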